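**Plan**

- The retrosynthesis first cuts the bond between the ketone carbonyl carbon and its α-CH2, giving salicylaldehyde 9 and a 4-oxygenated styrene. It then cuts the pyran ring (O1–C2 and C4–C4a) back to 3-prenyl-2,4-dihydroxybenzaldehyde 6 and prenal, and last the C-prenyl bond back to 2,4-dihydroxybenzaldehyde 1.
- Enabling feature: the free C7 hydroxyl sits ortho to the C6 carbonyl on the benzo ring of the chromene. O7 and the acyl carbon can hold rhodium in a five-membered chelate, so the ketone can arise by adding the formyl C–H of 9 across a vinylarene.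
- This gives the saturated CH2–CH2 link directly; no chalcone has to be reduced in the presence of the prenyl and chromene olefins. The aldehyde oxidation level is the only design element, and the one helper (an acetate on the remote phenol) is removed in the same flask.
- Forward order: O-alkylation, semihydrogenation and Claisen rearrangement place the prenyl group at C3 between the two oxygens. With C3 blocked, enal condensation through an ortho-quinone methide and oxa-6π closure can only build the pyran at C5 (linear chromene). Hydroacylation then joins the two halves.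
- Stereochemistry: the target has no stereocentre and no stereogenic double bond; the cis olefin of the pyran is fixed by the ring.

Key step: step 5

**Step 1**
Reactants: 1 2,4-dihydroxybenzaldehyde; 2 3-chloro-3-methylbut-1-yne
Product: 3 2-hydroxy-4-[(2-methylbut-3-yn-2-yl)oxy]benzaldehyde
Conditions: K2CO3 (1.2 equiv), KI (cat.), CuI (cat.), acetone, 55 °C
Reagents that add atoms: none
Why: Williamson-type O-alkylation with a tertiary propargylic chloride (copper-assisted ionisation) should occur only at the 4-OH, which is the more acidic hydroxyl, while the 2-OH is held in the hydrogen bond to the formyl group.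

**Step 2**
Reactants: 3 2-hydroxy-4-[(2-methylbut-3-yn-2-yl)oxy]benzaldehyde
Product: 4 2-hydroxy-4-[(2-methylbut-3-en-2-yl)oxy]benzaldehyde
Conditions: H2 (1 atm), Lindlar catalyst, quinoline, EtOAc, rt
Reagents that add atoms: none
Why: Lindlar semihydrogenation should stop at the terminal alkene and leave the aldehyde and the aryl ether untouched.

**Step 3**
Reactants: 4 2-hydroxy-4-[(2-methylbut-3-en-2-yl)oxy]benzaldehyde
Product: 6 2,4-dihydroxy-3-(3-methylbut-2-en-1-yl)benzaldehyde, via Claisen dienone 5 (not isolated)
Conditions: N,N-diethylaniline, 130 °C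
Reagents that add atoms: none
Why: Aromatic Claisen rearrangement of the 1,1-dimethylallyl ether delivers a normal prenyl group with allylic inversion, and C3 should be preferred over C5 because the hydrogen-bonded ortho-hydroxy formyl unit localises double-bond character in the C3–C4 bond; dienone 5 then tautomerises to the phenol.

**Step 4**
Reactants: 6 2,4-dihydroxy-3-(3-methylbut-2-en-1-yl)benzaldehyde; 7 3-methylbut-2-enal
Product: 9 7-hydroxy-2,2-dimethyl-8-(3-methylbut-2-en-1-yl)-2H-chromene-6-carbaldehyde, via ortho-quinone methide 8 (not isolated)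
Conditions: ethylenediammonium diacetate (20 mol%), 7 (2 equiv), xylene, 140 °C, water removal
Reagents that add atoms: none
Why: Amine-salt-catalysed phenol/enal condensation (formal [3+3] annulation) should proceed by attack of C5, the only free position ortho to the 4-OH, on the iminium of 7, elimination to the vinyl ortho-quinone methide 8 and oxa-6π electrocyclisation, so the prenyl group at C3 enforces the linear chromene.

**Step 5**
Reactants: 9 7-hydroxy-2,2-dimethyl-8-(3-methylbut-2-en-1-yl)-2H-chromene-6-carbaldehyde; 10 4-ethenylphenyl acetate
Product: 12 1-[7-hydroxy-2,2-dimethyl-8-(3-methylbut-2-en-1-yl)-2H-chromen-6-yl]-3-(4-hydroxyphenyl)propan-1-one (target), via aryl acetate 11 (not isolated)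
Conditions: [Rh(cod)OMe]2 (2.5 mol%), bulky monodentate phosphoramidite (SIPHOS-PE type, 5 mol%), K3PO4 (10 mol%), 10 (2.5 equiv), BHT (cat.), THF, 70 °C; then MeOH, K2CO3 (cat.), rt
Reagents that add atoms: none
Why: The C7 phenoxide of 9 binds Rh(I) and delivers it into the adjacent C6 formyl C–H bond, giving a five-membered O,C-chelated acyl rhodium(III) hydride (Rh, O7, C7, C6 and the acyl carbon) that is held back from decarbonylation; the vinyl group of 10 then coordinates and inserts into Rh–H with rhodium going to the terminal carbon, and C–C reductive elimination forms the C(=O)–CH2 bond. The closest known reaction type is the phenoxide-directed rhodium-catalysed intermolecular hydroacylation of terminal alkenes with salicylaldehydes, which gives linear 2-hydroxyaryl alkyl ketones. No ring of the product is closed (the rhodacycle is transient) and no stereocentre is formed, so the chirality of the ligand is irrelevant. The step needs linear over branched regioselectivity, which reversible hydride insertion together with the bulky ligand should secure by letting only the primary alkyl reach reductive elimination. It also needs chemoselectivity for the monosubstituted vinyl group, which should hold because the prenyl olefin is trisubstituted, the chromene olefin is cis-disubstituted next to a quaternary carbon, and ring closure onto the C8 prenyl group is geometrically impossible (C6 and C8 are meta). The acetate of 10 keeps the second phenol from competing for rhodium and is removed in the same flask by base-catalysed transesterification with methanol, which also returns any acetyl group that has migrated to O7.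

**Compound list**

1 | 2,4-dihydroxybenzaldehyde | O=Cc1ccc(O)cc1O | starting material
2 | 3-chloro-3-methylbut-1-yne | C#CC(C)(C)Cl | starting material
3 | 2-hydroxy-4-[(2-methylbut-3-yn-2-yl)oxy]benzaldehyde | O=Cc1ccc(OC(C)(C)C#C)cc1O | intermediate
4 | 2-hydroxy-4-[(2-methylbut-3-en-2-yl)oxy]benzaldehyde | O=Cc1ccc(OC(C)(C)C=C)cc1O | intermediate
5 | Claisen dienone, 2-hydroxy-3-(3-methylbut-2-en-1-yl)-4-oxocyclohexa-1,5-diene-1-carbaldehyde (racemic, not isolated) | O=CC1=C(O)C(CC=C(C)C)C(=O)C=C1 | intermediate
6 | 2,4-dihydroxy-3-(3-methylbut-2-en-1-yl)benzaldehyde | CC(C)=CCc1c(O)ccc(C=O)c1O | intermediate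
7 | 3-methylbut-2-enal | CC(C)=CC=O | starting material
8 | ortho-quinone methide, (3Z)-6-hydroxy-5-(3-methylbut-2-en-1-yl)-3-(3-methylbut-2-en-1-ylidene)-4-oxocyclohexa-1,5-diene-1-carbaldehyde (not isolated) | O=CC1=C/C(=C/C=C(C)C)C(=O)C(CC=C(C)C)=C1O | intermediate
9 | 7-hydroxy-2,2-dimethyl-8-(3-methylbut-2-en-1-yl)-2H-chromene-6-carbaldehyde | CC(C)=CCc1c(O)c(C=O)cc2c1OC(C)(C)C=C2 | intermediate
10 | 4-ethenylphenyl acetate (4-acetoxystyrene) | CC(=O)Oc1ccc(C=C)cc1 | starting material
11 | 4-{3-[7-hydroxy-2,2-dimethyl-8-(3-methylbut-2-en-1-yl)-2H-chromen-6-yl]-3-oxopropyl}phenyl acetate (not isolated) | CC(C)=CCc1c(O)c(C(=O)CCc2ccc(OC(C)=O)cc2)cc2c1OC(C)(C)C=C2 | intermediate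
12 | 1-[7-hydroxy-2,2-dimethyl-8-(3-methylbut-2-en-1-yl)-2H-chromen-6-yl]-3-(4-hydroxyphenyl)propan-1-one | CC(C)=CCc1c(O)c(C(=O)CCc2ccc(O)cc2)cc2c1OC(C)(C)C=C2 | target

**Step count and risks**

Total step count: 5. Longest linear sequence: 5 steps (1 to 12); 2, 7 and 10 are purchased.

Steps most likely to fail:

1. Step 5. The hydride may insert to give the benzylic rhodium alkyl and hence the branched ketone. The acyl rhodium hydride may also decarbonylate, the rhodium hydride may move the prenyl double bond, or the styrene may polymerise. The fallback sets out from 9 and comes back at 12. Commercial 4-(2-bromoethyl)phenol (Oc1ccc(CCBr)cc1) would be silylated (TBSCl, imidazole, DMF) to tert-butyl[4-(2-bromoethyl)phenoxy]dimethylsilane F1, and magnesium in THF should convert this into {2-[4-(tert-butyldimethylsilyloxy)phenyl]ethyl}magnesium bromide F2. About 2.5 equiv of F2 would be added to 9 at -40 to 0 °C; the first equivalent is consumed by the phenol and the second adds to the formyl group. Aqueous work-up should give racemic 1-[7-hydroxy-2,2-dimethyl-8-(3-methylbut-2-en-1-yl)-2H-chromen-6-yl]-3-[4-(tert-butyldimethylsilyloxy)phenyl]propan-1-ol F3. Activated MnO2 in CH2Cl2 should oxidise this ortho-hydroxybenzylic alcohol, without touching the olefins, to 1-[7-hydroxy-2,2-dimethyl-8-(3-methylbut-2-en-1-yl)-2H-chromen-6-yl]-3-[4-(tert-butyldimethylsilyloxy)phenyl]propan-1-one F4. TBAF buffered with AcOH in THF at 0 °C would then free the phenol to give 12.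

2. Step 4. Carbon attack by the hindered, formyl-deactivated phenol may be slow. The salicylaldehyde unit may instead enter an oxa-Michael/aldol domino with the enal, or the ortho-prenyl phenol may cyclise to a chroman on prolonged heating. The fallback sets out from 6 and comes back at 9. The 4-OH of 6 would be alkylated with 2 (K2CO3, KI, CuI, acetone, as in step 1) to give 2-hydroxy-4-[(2-methylbut-3-yn-2-yl)oxy]-3-(3-methylbut-2-en-1-yl)benzaldehyde F5. Heating F5 in N,N-diethylaniline at about 180 °C should trigger propargyl Claisen rearrangement to C5 (C3 is blocked), tautomerisation, a [1,5]-hydrogen shift to the same ortho-quinone methide 8 and oxa-6π closure to 9.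

3. Step 3. The allyl group may migrate to C5 instead of C3, or the ortho-prenyl phenol formed may cyclise thermally. The fallback sets out from 1 and comes back at 6, bypassing steps 1 to 3. The phenoxide of 1 would be C-prenylated directly with 1-bromo-3-methylbut-2-ene (CC(C)=CCBr) in aqueous KOH at 0 °C to rt, where alkylation at C3 between the two oxygens is the preferred C-alkylation, followed by chromatographic separation. This fallback makes no compound outside the list (F0).

**Further compounds**

F1 | step 5 | tert-butyl[4-(2-bromoethyl)phenoxy]dimethylsilane | CC(C)(C)[Si](C)(C)Oc1ccc(CCBr)cc1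
F2 | step 5 | {2-[4-(tert-butyldimethylsilyloxy)phenyl]ethyl}magnesium bromide | CC(C)(C)[Si](C)(C)Oc1ccc(CC[Mg]Br)cc1
F3 | step 5 | rac-1-[7-hydroxy-2,2-dimethyl-8-(3-methylbut-2-en-1-yl)-2H-chromen-6-yl]-3-[4-(tert-butyldimethylsilyloxy)phenyl]propan-1-ol | CC(C)=CCc1c(O)c(C(O)CCc2ccc(O[Si](C)(C)C(C)(C)C)cc2)cc2c1OC(C)(C)C=C2
F4 | step 5 | 1-[7-hydroxy-2,2-dimethyl-8-(3-methylbut-2-en-1-yl)-2H-chromen-6-yl]-3-[4-(tert-butyldimethylsilyloxy)phenyl]propan-1-one | CC(C)=CCc1c(O)c(C(=O)CCc2ccc(O[Si](C)(C)C(C)(C)C)cc2)cc2c1OC(C)(C)C=C2
F5 | step 4 | 2-hydroxy-4-[(2-methylbut-3-yn-2-yl)oxy]-3-(3-methylbut-2-en-1-yl)benzaldehyde | CC(C)=CCc1c(OC(C)(C)C#C)ccc(C=O)c1O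
F0 | step 3 | none | none
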